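## Retrosynthetic overview

1. Target ⇒ C-alkylated phlorisovalerophenone + two prenyl bromides (base-mediated dearomatizing gem-diprenylation, last step). The six-membered ring is bought as phloroglucinol and never built.
2. Aryl–CH2 bond ⇒ phlorisovalerophenone + cyclopentane ketol aldehyde (reductive alkylation through an o-quinone methide).
3. Ketol aldehyde ⇒ α,β-epoxy aldehyde by reductive cleavage of the Cα–O bond only. The tertiary C–O bond of the target is the oxirane bond that survives.
4. Key step: both oxirane C–O bonds are made by nucleophilic epoxidation anti to the isopropenyl group, in the same flask as the amine-mediated cyclodehydration of (S)-3-isopropenyl-6-oxoheptanal (from (S)-limonene by ozonolysis).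
5. Ring order: the cyclopentane first and the oxirane in the same step (opened one step later); no other ring is formed.

Assumption: the trione core of the target is drawn as one of its equilibrating enol tautomers; the route delivers that compound as the tautomeric mixture.

## Route

Step 1
Reactants: 1 (S)-(−)-limonene
Product: 3 (3S)-6-oxo-3-(prop-1-en-2-yl)heptanal, via ozonide 2 (not isolated)
Conditions: O3 (1.0 equiv), CH2Cl2, −78 °C; then Me2S, −78 → 23 °C
Reagents that add atoms: ozone, [O-][O+]=O
Why: Criegee ozonolysis: with one equivalent of ozone at −78 °C the electron-richer trisubstituted ring alkene reacts ahead of the 1,1-disubstituted isopropenyl group, Me2S reduces ozonide 2 to the keto aldehyde, and the stereocentre is not touched.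

Step 2
Reactants: 3 (3S)-6-oxo-3-(prop-1-en-2-yl)heptanal
Product: 5 (1R,2R,5S)-5-methyl-2-(prop-1-en-2-yl)-6-oxabicyclo[3.1.0]hexane-1-carbaldehyde, via cyclopentene carbaldehyde 4 (not isolated)
Conditions: pyrrolidinium trifluoroacetate (20 mol%), CH2Cl2, 23 °C, 4 h; then tBuOOH (5.5 M in decane, 1.3 equiv), 0 → 23 °C
Reagents that add atoms: tert-butyl hydroperoxide, CC(C)(C)OO
Why: Proposed new method: one secondary-amine salt is meant to run two catalytic cycles in relay, namely enamine formation at the aldehyde of 3, 5-exo aldol attack on the methyl ketone and dehydration to the conjugated iminium ion of enal 4 (the known amine/acid aldol cyclodehydration, which closes the cyclopentene), then oxa-Michael addition of tBuOOH to the β-carbon of that iminium ion (this makes the tertiary C–O bond) and closure of the resulting enamine onto the proximal peroxide oxygen with loss of tBuOH (Weitz–Scheffer-type, as in iminium-catalysed enal epoxidation), the water from the dehydration hydrolysing the epoxy iminium ion; because the peroxide addition is reversible and the ring closure takes place at the carbon next to the isopropenyl-bearing stereocentre, the oxirane (both new stereocentres) should form on the face anti to isopropenyl (expected dr about 6:1 or better), and what is new is the merger of the two cycles and the use of a tetrasubstituted cyclopentene carbaldehyde, whose hindered iminium ion is here born by dehydration and need not be formed by condensation.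

Step 3
Reactants: 5 (1R,2R,5S)-5-methyl-2-(prop-1-en-2-yl)-6-oxabicyclo[3.1.0]hexane-1-carbaldehyde
Product: 7 (1R,2S,5S)-2-hydroxy-2-methyl-5-(prop-1-en-2-yl)cyclopentane-1-carbaldehyde, via C1-epimeric ketol aldehyde 6 (not isolated)
Conditions: SmI2 (2.2 equiv), THF/MeOH (4:1), −90 °C, 10 min; pH 7 buffer; then L-proline (10 mol%), EtOH, 23 °C
Reagents that add atoms: none
Why: Reductive ring opening of an α,β-epoxy carbonyl compound by SmI2 (two single-electron transfers from divalent samarium through the carbonyl cleave only the Cα–O bond, as known for epoxy ketones, and an aliphatic aldehyde is not reduced at −90 °C), so the tertiary C–O bond keeps its configuration, and the new C1–H centre, which kinetic protonation delivers partly as epimer 6, is equilibrated through the proline enamine to 7, the isomer with the formyl group trans to isopropenyl and methyl and cis to hydroxyl.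

Step 4
Reactants: 8 phloroglucinol; 9 isovaleryl chloride (3-methylbutanoyl chloride)
Product: 10 phlorisovalerophenone, 3-methyl-1-(2,4,6-trihydroxyphenyl)butan-1-one
Conditions: AlCl3 (3 equiv), PhNO2/CH2Cl2, 0 → 40 °C; aq. HCl
Reagents that add atoms: none
Why: Friedel–Crafts acylation of the very electron-rich arene; the chelated aryl ketone is deactivated, so the reaction stops after one acyl group, and no stereocentre is involved.

Step 5
Reactants: 7 (1R,2S,5S)-2-hydroxy-2-methyl-5-(prop-1-en-2-yl)cyclopentane-1-carbaldehyde; 10 phlorisovalerophenone (3 equiv)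
Product: 12 1-[3-{[(1R,2S,5S)-2-hydroxy-2-methyl-5-(prop-1-en-2-yl)cyclopentyl]methyl}-2,4,6-trihydroxyphenyl]-3-methylbutan-1-one, via o-quinone methide 11 (not isolated)
Conditions: L-proline (20 mol%), Hantzsch ester (diethyl 2,6-dimethyl-1,4-dihydropyridine-3,5-dicarboxylate, 1.2 equiv), CH2Cl2/EtOH (1:1), 23 °C
Reagents that add atoms: none
Why: Three-component reductive alkylation: proline-mediated Knoevenagel-type condensation of aldehyde 7 with a free ring carbon of 10 gives o-quinone methide 11, which is reduced at once by conjugate hydride transfer from the Hantzsch ester, excess 10 suppresses double alkylation, and no stereocentre is formed while C1' stays in its thermodynamically preferred trans configuration under the enamine-forming conditions.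

Step 6
Reactants: 12 1-[3-{[(1R,2S,5S)-2-hydroxy-2-methyl-5-(prop-1-en-2-yl)cyclopentyl]methyl}-2,4,6-trihydroxyphenyl]-3-methylbutan-1-one; 13 prenyl bromide (1-bromo-3-methylbut-2-ene, 2.3 equiv)
Product: 15 3,5-dihydroxy-4-{[(1R,2S,5S)-2-hydroxy-2-methyl-5-(prop-1-en-2-yl)cyclopentyl]methyl}-2-(3-methylbutanoyl)-6,6-bis(3-methylbut-2-en-1-yl)cyclohexa-2,4-dien-1-one (CNP0332156.1), via monoprenyl arene 14 (not isolated)
Conditions: 10% aq. KOH, 0 → 23 °C; then 1 M HCl
Reagents that add atoms: none
Why: Twofold base-mediated C-prenylation of the phloroglucinolate (the alkylative dearomatization used to make hop beta-acids): the only free ring carbon is alkylated to 14 and then a second time, because this carbon is less hindered than the one bearing the branched cyclopentylmethyl group and the gem-dialkylated trione is stabilized as a vinylogous acid anion; no stereocentre is formed or touched.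

## Compound list

1 | (S)-(−)-limonene, (4S)-1-methyl-4-(prop-1-en-2-yl)cyclohex-1-ene | CC1=CC[C@H](CC1)C(C)=C | starting material
2 | ozonide of the ring alkene of 1, 1-methyl-4-(prop-1-en-2-yl)-7,8,9-trioxabicyclo[4.2.1]nonane (isopropenyl-bearing centre as in 1, acetal centres as formed) | CC12CC[C@@H](CC(OO1)O2)C(C)=C | intermediate
3 | (3S)-6-oxo-3-(prop-1-en-2-yl)heptanal | O=CC[C@H](CCC(C)=O)C(C)=C | intermediate
4 | (5R)-2-methyl-5-(prop-1-en-2-yl)cyclopent-1-ene-1-carbaldehyde | O=CC1=C(C)CC[C@@H]1C(C)=C | intermediate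
5 | (1R,2R,5S)-5-methyl-2-(prop-1-en-2-yl)-6-oxabicyclo[3.1.0]hexane-1-carbaldehyde (oxirane oxygen anti to isopropenyl) | O=C[C@]12O[C@@]1(C)CC[C@@H]2C(C)=C | intermediate
6 | (1S,2S,5S)-2-hydroxy-2-methyl-5-(prop-1-en-2-yl)cyclopentane-1-carbaldehyde (C1 epimer of 7) | C=C(C)[C@H]1CC[C@](C)(O)[C@H]1C=O | intermediate
7 | (1R,2S,5S)-2-hydroxy-2-methyl-5-(prop-1-en-2-yl)cyclopentane-1-carbaldehyde (CHO cis to OH, trans to isopropenyl) | C=C(C)[C@H]1CC[C@](C)(O)[C@@H]1C=O | intermediate
8 | phloroglucinol, benzene-1,3,5-triol | Oc1cc(O)cc(O)c1 | starting material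
9 | isovaleryl chloride, 3-methylbutanoyl chloride | CC(C)CC(=O)Cl | starting material
10 | phlorisovalerophenone, 3-methyl-1-(2,4,6-trihydroxyphenyl)butan-1-one | CC(C)CC(=O)c1c(O)cc(O)cc1O | intermediate
11 | 3,5-dihydroxy-6-{[(1R,2S,5S)-2-hydroxy-2-methyl-5-(prop-1-en-2-yl)cyclopentyl]methylidene}-4-(3-methylbutanoyl)cyclohexa-2,4-dien-1-one (o-quinone methide, alkene geometry not defined) | C=C(C)[C@H]1CC[C@](C)(O)[C@@H]1C=C2C(=O)C=C(O)C(C(=O)CC(C)C)=C2O | intermediate
12 | 1-[3-{[(1R,2S,5S)-2-hydroxy-2-methyl-5-(prop-1-en-2-yl)cyclopentyl]methyl}-2,4,6-trihydroxyphenyl]-3-methylbutan-1-one | C=C(C)[C@H]1CC[C@](C)(O)[C@@H]1Cc1c(O)cc(O)c(C(=O)CC(C)C)c1O | intermediate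
13 | prenyl bromide, 1-bromo-3-methylbut-2-ene | CC(C)=CCBr | starting material
14 | 1-[3-{[(1R,2S,5S)-2-hydroxy-2-methyl-5-(prop-1-en-2-yl)cyclopentyl]methyl}-2,4,6-trihydroxy-5-(3-methylbut-2-en-1-yl)phenyl]-3-methylbutan-1-one | C=C(C)[C@H]1CC[C@](C)(O)[C@@H]1Cc1c(O)c(CC=C(C)C)c(O)c(C(=O)CC(C)C)c1O | intermediate
15 | 3,5-dihydroxy-4-{[(1R,2S,5S)-2-hydroxy-2-methyl-5-(prop-1-en-2-yl)cyclopentyl]methyl}-2-(3-methylbutanoyl)-6,6-bis(3-methylbut-2-en-1-yl)cyclohexa-2,4-dien-1-one (CNP0332156.1) | C=C(C)[C@H]1CC[C@](C)(O)[C@@H]1CC1=C(O)C(CC=C(C)C)(CC=C(C)C)C(=O)C(C(=O)CC(C)C)=C1O | target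

## Step count and risks

Total steps: 6. Longest linear sequence: 5 steps (steps 1, 2, 3, 5, 6); step 4 is a one-step side branch.

The three steps most likely to fail:

**Step 2 (the proposed new relay).** The peroxide may add slowly or with poor facial selectivity to the hindered iminium ion, or the aldehyde may be oxidized. The fallback uses known chemistry only and sets out from 3. Cyclodehydration with piperidine/AcOH (benzene, 80 °C) gives isolated enal 4. Luche reduction (NaBH4, CeCl3·7H2O, MeOH, 0 °C) gives the allylic alcohol [(5R)-2-methyl-5-(prop-1-en-2-yl)cyclopent-1-en-1-yl]methanol F1. Hydroxyl-directed electrophilic epoxidation (VO(acac)2, tBuOOH, CH2Cl2, 0 °C) touches only the tetrasubstituted alkene, anti to isopropenyl, and gives the epoxy alcohol [(1S,2R,5S)-5-methyl-2-(prop-1-en-2-yl)-6-oxabicyclo[3.1.0]hexan-1-yl]methanol F2. Dess–Martin oxidation (NaHCO3, CH2Cl2) then gives 5, where the route is rejoined. This replaces the nucleophilic oxygen transfer by a directed electrophilic one.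

**Step 3 (reductive oxirane opening next to an aldehyde).** Pinacol coupling, aldehyde reduction or retro-aldol cleavage could compete. The fallback sets out from 5 and avoids any external reductant at the epoxide stage. Carbene-catalysed internal redox esterification (3-benzyl-5-(2-hydroxyethyl)-4-methylthiazolium chloride 10 mol%, iPr2NEt, MeOH, CH2Cl2, 30 °C) opens the oxirane at Cα and gives methyl (1R,2S,5S)-2-hydroxy-2-methyl-5-(prop-1-en-2-yl)cyclopentane-1-carboxylate F3. LiAlH4 (THF, 0 °C) gives (1S,2S,3S)-2-(hydroxymethyl)-1-methyl-3-(prop-1-en-2-yl)cyclopentan-1-ol F4. Selective oxidation of the primary alcohol (TEMPO, PhI(OAc)2, CH2Cl2) returns to 7; any C1 epimer converges there under the same proline equilibration.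

**Step 5 (coupling of the free ketol aldehyde).** Retro-aldol cleavage or dehydration of 7 under amine catalysis, and tautomerization of the o-quinone methide, are the risks. The fallback sets out from 7 and masks the tertiary alcohol. TESOTf, 2,6-lutidine (CH2Cl2, −78 °C) gives (1R,2S,5S)-2-methyl-5-(prop-1-en-2-yl)-2-[(triethylsilyl)oxy]cyclopentane-1-carbaldehyde F5. The same proline/Hantzsch ester coupling with 10 runs through the silylated o-quinone methide 3,5-dihydroxy-6-({(1R,2S,5S)-2-methyl-5-(prop-1-en-2-yl)-2-[(triethylsilyl)oxy]cyclopentyl}methylidene)-4-(3-methylbutanoyl)cyclohexa-2,4-dien-1-one F6 to the silyl ether 1-[2,4,6-trihydroxy-3-({(1R,2S,5S)-2-methyl-5-(prop-1-en-2-yl)-2-[(triethylsilyl)oxy]cyclopentyl}methyl)phenyl]-3-methylbutan-1-one F7. HF·pyridine (THF, 0 °C) releases 12, where the route is rejoined.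

Further compounds
F1 | step 2 | [(5R)-2-methyl-5-(prop-1-en-2-yl)cyclopent-1-en-1-yl]methanol | OCC1=C(C)CC[C@@H]1C(C)=C
F2 | step 2 | [(1S,2R,5S)-5-methyl-2-(prop-1-en-2-yl)-6-oxabicyclo[3.1.0]hexan-1-yl]methanol | OC[C@]12O[C@@]1(C)CC[C@@H]2C(C)=C
F3 | step 3 | methyl (1R,2S,5S)-2-hydroxy-2-methyl-5-(prop-1-en-2-yl)cyclopentane-1-carboxylate | C=C(C)[C@H]1CC[C@](C)(O)[C@@H]1C(=O)OC
F4 | step 3 | (1S,2S,3S)-2-(hydroxymethyl)-1-methyl-3-(prop-1-en-2-yl)cyclopentan-1-ol | C=C(C)[C@H]1CC[C@](C)(O)[C@@H]1CO
F5 | step 5 | (1R,2S,5S)-2-methyl-5-(prop-1-en-2-yl)-2-[(triethylsilyl)oxy]cyclopentane-1-carbaldehyde | C=C(C)[C@H]1CC[C@](C)(O[Si](CC)(CC)CC)[C@@H]1C=O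
F6 | step 5 | 3,5-dihydroxy-6-({(1R,2S,5S)-2-methyl-5-(prop-1-en-2-yl)-2-[(triethylsilyl)oxy]cyclopentyl}methylidene)-4-(3-methylbutanoyl)cyclohexa-2,4-dien-1-one | C=C(C)[C@H]1CC[C@](C)(O[Si](CC)(CC)CC)[C@@H]1C=C2C(=O)C=C(O)C(C(=O)CC(C)C)=C2O
F7 | step 5 | 1-[2,4,6-trihydroxy-3-({(1R,2S,5S)-2-methyl-5-(prop-1-en-2-yl)-2-[(triethylsilyl)oxy]cyclopentyl}methyl)phenyl]-3-methylbutan-1-one | C=C(C)[C@H]1CC[C@](C)(O[Si](CC)(CC)CC)[C@@H]1Cc1c(O)cc(O)c(C(=O)CC(C)C)c1O
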